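## Plan

1. Locants: side chain C1 (ArOCH2), C2 (CHOH), C3 (C(CH3)OH), C4, C5 (lactone CH–O), C6, C7 (CHCH3), C8 (lactone C=O); O2, O3 and O5 sit on C2, C3 and C5. Hardest feature: four stereocentres on an open chain, with a tertiary carbinol C3 whose CH3 and CH2 arms are nearly alike and whose O3 is anti to both O2 and O5.
2. Enabling feature: C3(CH3)–C4H2–C5H(O)–C6H2–C7(CH3) is a hidden mirror-symmetric segment, and C8 on C7 is only one oxygen (O3) away from C3. Deleting O3 (retro-Baeyer–Villiger) folds C3–C8 into a meso 4-oxy-2,6-dimethylcyclohexanone, the perhydro form of 2,6-dimethylhydroquinone, in which C2–C1 lies 1,3-diaxial to O5.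
3. Cuts: C1–OAr (epoxide opening); acyl swap C8–O5 → C8–O3 with C1(=O)–O5; O3 removed from C3–O3–C8 (temporary C3–C8 bond); C2–C3 (aldol) across a temporary glyoxylate ester tether C1(=O)–O5.
4. Forward: arene → cyclohexane ring (steps 1–3) → δ-lactone ring closed onto it (step 6, 2-oxabicyclo[3.3.1]nonane) → carbocycle expanded by O3 (step 7) → tether cut and γ-lactone formed when O5 captures C8 (step 8) → coumarin joined last (steps 9–10).
5. Stereochemistry: the C5/C7 relation comes from equilibration and equatorial hydride delivery. C3 and C2 come from the tether. The absolute configuration of all four comes from one chiral phosphoric acid that picks one of two enantiotopic α-carbons, and the Baeyer–Villiger migration retains C3.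

Key step: step 6

Remark: 7-hydroxy-8-methoxycoumarin (daphnetin 8-methyl ether) is taken as a catalogue compound.
Remark: the sense of induction of the phosphoric acid in step 6 cannot be derived from precedent. (R)-TRIP is written, and its commercial antipode is used instead if the first run shows the mirror-image series.

## Route

Step 1
Reactants: 1 2,6-dimethylbenzene-1,4-diol (2,6-dimethylhydroquinone)
Product: 2 2,6-dimethylcyclohexane-1,4-diol (mixture of stereoisomers)
Conditions: H2 (80 bar), 5% Rh/Al2O3, i-PrOH, 80 °C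
Reagents that add atoms: none
Why: Heterogeneous arene hydrogenation of phenols over rhodium runs with little C–O hydrogenolysis, and the configuration of 2 does not matter because every centre is erased, equilibrated or reset in steps 2 and 3.

Step 2
Reactants: 2 2,6-dimethylcyclohexane-1,4-diol
Product: 3 (2R,6S)-2,6-dimethylcyclohexane-1,4-dione (meso; methyls cis)
Conditions: aq NaOCl (2.3 equiv), AcOH, 0→20 °C; then DBU (10 mol %), CH2Cl2, 20 °C, N2
Reagents that add atoms: none
Why: Hypochlorite/acetic acid oxidation of secondary alcohols takes both carbinols to ketones, and base equilibration through the C8 enolate should settle both methyl groups equatorial, that is cis.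

Step 3
Reactants: 3 (2R,6S)-2,6-dimethylcyclohexane-1,4-dione
Product: 4 (2R,4s,6S)-4-hydroxy-2,6-dimethylcyclohexan-1-one (meso; OH axial and trans to both equatorial methyls)
Conditions: L-Selectride (1.0 equiv), THF, −78 °C; then 30% H2O2, pH 7 buffer, 0 °C
Reagents that add atoms: none
Why: The bulky trialkylborohydride should reduce the unflanked C5 carbonyl much faster than C8=O, which is walled in by two α-methyls, and should attack along the equatorial trajectory as it does with cis-3,5-dimethylcyclohexanone, which puts O5 axial and trans to the methyls.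

Step 4
Reactants: 4 (2R,4s,6S)-4-hydroxy-2,6-dimethylcyclohexan-1-one
Product: 5 (1s,3R,5S)-3,5-dimethyl-4-oxocyclohexyl prop-2-enoate (meso acrylate)
Conditions: acryloyl chloride, Et3N, BHT (trace), CH2Cl2, 0 °C
Reagents that add atoms: acryloyl chloride C=CC(=O)Cl
Why: Plain O-acylation of a secondary alcohol by an acid chloride leaves the C5–O bond untouched and installs a storable, latent glyoxylate.

Step 5
Reactants: 5 (1s,3R,5S)-3,5-dimethyl-4-oxocyclohexyl prop-2-enoate
Product: 7 (1s,3R,5S)-3,5-dimethyl-4-oxocyclohexyl 2-oxoacetate (meso glyoxylate), via secondary ozonide 6 (not isolated)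
Conditions: O3, CH2Cl2, −78 °C; then Me2S, −78→20 °C; azeotropic drying with toluene, used at once
Reagents that add atoms: ozone [O-][O+]=O
Why: Ozonolysis cleaves the only C=C bond and the reductive work-up gives the glyoxylate ester, while ketone and ester are inert and the cold, neutral medium avoids a premature racemic aldolisation.

Step 6
Reactants: 7 (1s,3R,5S)-3,5-dimethyl-4-oxocyclohexyl 2-oxoacetate
Product: 9 (1S,4R,5R,7S)-4-hydroxy-5,7-dimethyl-2-oxabicyclo[3.3.1]nonane-3,6-dione, via enol 8 (not isolated)
Conditions: (R)-TRIP (10 mol %), toluene (0.02 M), 4 Å MS, 50 °C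
Reagents that add atoms: none
Why: Proposed new method: the phosphoric acid turns ketone 7 reversibly into its only possible enol, the tetrasubstituted C8(OH)=C3(CH3) enol 8 or its mirror image at C7, and then bridges the enol O–H (to P=O) and the formyl oxygen (to P–OH), so that C3 adds to C2 in a closed, ene-like transition state. The closest known reaction types are the chiral-phosphoric-acid-catalysed direct aldol of cyclohexanone with ethyl glyoxylate, enol catalysis of α-branched cyclic ketones and the amine-catalysed desymmetrising aldolisation of σ-symmetric 4-(3-oxopropyl)cyclohexanones to bicyclo[3.3.1]nonanes; new is their union in an ester-tethered case that forms a quaternary carbon. The one ring that closes is the δ-lactone O5–C1–C2–C3–C4–C5, by a 6-(enolexo)-exo-trig aldolisation that gives a chair–chair 2-oxabicyclo[3.3.1]nonane. C3 is controlled by the tether, because the three-atom arm O5–C1–C2 on the axial oxygen reaches only the ring face cis to O5, so C2 becomes axial and the C3 methyl equatorial and cis to the C7 methyl; C2 is controlled by the same ring, since C1 is held anti to the C3 methyl and the formyl oxygen must lie gauche to C8–OH to stay in the hydrogen-bond relay, which places O2 equatorial on the lactone ring (4R); C5 and C7 already have the right relative configuration and become stereogenic in the absolute sense when the catalyst picks C3 over its enantiotopic twin C7. The selectivity needed is therefore only enantiotopic-group selection and cyclisation over oligomerisation: there is no second kind of enolisable position next to C8, O5 is γ to the ketone so that no β-elimination competes, and high dilution favours ring closure. Because enolisation is reversible, any stereoisomer of 7 at the methyl-bearing carbons feeds the same productive enol, and the equatorial C7 methyl of the locked bicycle is also the thermodynamic one.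

Step 7
Reactants: 9 (1S,4R,5R,7S)-4-hydroxy-5,7-dimethyl-2-oxabicyclo[3.3.1]nonane-3,6-dione
Product: 10 (1R,4S,6S,9R)-9-hydroxy-1,4-dimethyl-2,7-dioxabicyclo[4.3.1]decane-3,8-dione
Conditions: mCPBA (2 equiv), CH2Cl2, 25 °C
Reagents that add atoms: mCPBA OOC(=O)c1cccc(Cl)c1
Why: In the Baeyer–Villiger oxidation the fully substituted C3 should outrank the secondary C7 in migratory aptitude and migrates with retention, so the temporary C3–C8 bond becomes C3–O3–C8 with the correct tertiary C–O configuration, while lactone and hydroxyl are inert to the peracid.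

Step 8
Reactants: 10 (1R,4S,6S,9R)-9-hydroxy-1,4-dimethyl-2,7-dioxabicyclo[4.3.1]decane-3,8-dione
Product: 12 (3S,5S)-3-methyl-5-[(2R,3S)-2,3,4-trihydroxy-2-methylbutyl]oxolan-2-one, via oxepanone triol 11 (not isolated)
Conditions: BH3·SMe2 (1.2 equiv), NaBH4 (5 mol %), THF, 0→20 °C; MeOH quench; then CSA (5 mol %), CH2Cl2, 20 °C
Reagents that add atoms: none
Why: In the hydroxyl-directed borane reduction of an α-hydroxy ester the O2–borane adduct delivers hydride through a five-membered chelate to C1 only, C8 being remote and shielded as the ester of a tertiary alcohol, and the freed O5–H then takes over C8 under acid catalysis (translactonisation) because a γ-lactone of a secondary alcohol is far more stable than a seven-membered lactone of a tertiary one, with no stereocentre touched.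

Step 9
Reactants: 12 (3S,5S)-3-methyl-5-[(2R,3S)-2,3,4-trihydroxy-2-methylbutyl]oxolan-2-one
Product: 13 (2S,3R)-2,3-dihydroxy-3-methyl-4-[(2S,4S)-4-methyl-5-oxooxolan-2-yl]butyl 4-methylbenzenesulfonate
Conditions: TsCl (1.05 equiv), Bu2SnO (2 mol %), Et3N, CH2Cl2, 0→20 °C
Reagents that add atoms: p-toluenesulfonyl chloride Cc1ccc(cc1)S(=O)(=O)Cl
Why: Stannylene-acetal-catalysed monosulfonylation of a terminal 1,2-diol is selective for the primary hydroxyl over the secondary and tertiary ones.

Step 10
Reactants: 13 (2S,3R)-2,3-dihydroxy-3-methyl-4-[(2S,4S)-4-methyl-5-oxooxolan-2-yl]butyl 4-methylbenzenesulfonate; 14 7-hydroxy-8-methoxy-2H-chromen-2-one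
Product: 16 7-{[(2S,3R)-2,3-dihydroxy-3-methyl-4-[(2S,4S)-4-methyl-5-oxooxolan-2-yl]butyl]oxy}-8-methoxy-2H-chromen-2-one (target), via epoxy alcohol 15 (not isolated)
Conditions: K2CO3 (1.5 equiv), dry DMF, 25 °C; then 14 (1.1 equiv), 70 °C
Reagents that add atoms: none
Why: Intramolecular Williamson closure of O2 onto C1 leaves the C2–O bond intact, the acidic coumarin phenol then opens the terminal epoxide by SN2 at the unhindered CH2, a Payne shift to the 2,3-epoxide is reversible and unproductive so that C2 and C3 are not scrambled, and both lactones tolerate carbonate in dry DMF.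

## Compound list

1 | 2,6-dimethylbenzene-1,4-diol | Cc1cc(O)cc(C)c1O | starting material
2 | 2,6-dimethylcyclohexane-1,4-diol (mixture of stereoisomers) | CC1CC(O)CC(C)C1O | intermediate
3 | (2R,6S)-2,6-dimethylcyclohexane-1,4-dione (meso) | C[C@H]1CC(=O)C[C@@H](C)C1=O | intermediate
4 | (2R,4s,6S)-4-hydroxy-2,6-dimethylcyclohexan-1-one (meso) | O[C@@H]1C[C@@H](C)C(=O)[C@@H](C)C1 | intermediate
5 | (1s,3R,5S)-3,5-dimethyl-4-oxocyclohexyl prop-2-enoate (meso) | C=CC(=O)O[C@@H]1C[C@@H](C)C(=O)[C@@H](C)C1 | intermediate
6 | (1s,3R,5S)-3,5-dimethyl-4-oxocyclohexyl 1,2,4-trioxolane-3-carboxylate (trioxolane carbon undefined) | O=C(O[C@@H]1C[C@@H](C)C(=O)[C@@H](C)C1)C1OCOO1 | intermediate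
7 | (1s,3R,5S)-3,5-dimethyl-4-oxocyclohexyl 2-oxoacetate (meso) | O=CC(=O)O[C@@H]1C[C@@H](C)C(=O)[C@@H](C)C1 | intermediate
8 | (1S,5S)-4-hydroxy-3,5-dimethylcyclohex-3-en-1-yl 2-oxoacetate | O=CC(=O)O[C@@H]1CC(C)=C(O)[C@@H](C)C1 | intermediate
9 | (1S,4R,5R,7S)-4-hydroxy-5,7-dimethyl-2-oxabicyclo[3.3.1]nonane-3,6-dione | C[C@H]1C[C@H]2C[C@@](C)(C1=O)[C@@H](O)C(=O)O2 | intermediate
10 | (1R,4S,6S,9R)-9-hydroxy-1,4-dimethyl-2,7-dioxabicyclo[4.3.1]decane-3,8-dione | C[C@H]1C[C@H]2C[C@@](C)(OC1=O)[C@@H](O)C(=O)O2 | intermediate
11 | (3S,5S,7R)-7-[(1S)-1,2-dihydroxyethyl]-5-hydroxy-3,7-dimethyloxepan-2-one | C[C@H]1C[C@H](O)C[C@@](C)(OC1=O)[C@@H](O)CO | intermediate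
12 | (3S,5S)-3-methyl-5-[(2R,3S)-2,3,4-trihydroxy-2-methylbutyl]oxolan-2-one | OC[C@H](O)[C@](C)(O)C[C@@H]1C[C@H](C)C(=O)O1 | intermediate
13 | (2S,3R)-2,3-dihydroxy-3-methyl-4-[(2S,4S)-4-methyl-5-oxooxolan-2-yl]butyl 4-methylbenzenesulfonate | Cc1ccc(cc1)S(=O)(=O)OC[C@H](O)[C@](C)(O)C[C@@H]1C[C@H](C)C(=O)O1 | intermediate
14 | 7-hydroxy-8-methoxy-2H-chromen-2-one | COc1c(O)ccc2ccc(=O)oc12 | starting material
15 | (3S,5S)-5-{(2R)-2-hydroxy-2-[(2S)-oxiran-2-yl]propyl}-3-methyloxolan-2-one | C1O[C@@H]1[C@](C)(O)C[C@@H]2C[C@H](C)C(=O)O2 | intermediate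
16 | 7-{[(2S,3R)-2,3-dihydroxy-3-methyl-4-[(2S,4S)-4-methyl-5-oxooxolan-2-yl]butyl]oxy}-8-methoxy-2H-chromen-2-one | COc1c(OC[C@H](O)[C@](C)(O)C[C@@H]2C[C@H](C)C(=O)O2)ccc2ccc(=O)oc12 | target

## Step count and risks

Total step count: 10. Longest linear sequence: 10 steps (1 → 16); 14 enters in the last step.

**Step 6.** The catalyst may discriminate poorly between the two enantiotopic α-carbons. Enolisation of the hindered ketone and rotation of the ester into its less stable lactone-type rotamer may also be so slow that oligomerisation of the glyoxylate wins.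

The fallback sets out from 3 and comes back at 9.
- The unhindered C5 carbonyl of 3 is ketalised selectively (ethylene glycol, p-TsOH, toluene, water removal) to the meso ketal (7R,9S)-7,9-dimethyl-1,4-dioxaspiro[4.5]decan-8-one F1.
- Enantioselective deprotonation with C2-symmetric lithium bis(1-phenylethyl)amide/LiCl and in-situ TMSCl quench, a desymmetrisation known for cis-2,6-dimethylcyclohexanone itself (amide antipode chosen for the 9S product by the first run), gives the silyl enol ether {[(9S)-7,9-dimethyl-1,4-dioxaspiro[4.5]dec-7-en-8-yl]oxy}trimethylsilane F2.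
- A Mukaiyama aldol with ethyl glyoxylate (MgBr2·OEt2, CH2Cl2, −78 °C), by axial attack anti to the C7 methyl, gives ethyl (2R)-2-hydroxy-2-[(7R,9S)-7,9-dimethyl-8-oxo-1,4-dioxaspiro[4.5]decan-7-yl]acetate F3. A C2 epimer would be removed here.
- Aqueous acid frees the C5 ketone to give ethyl (2R)-2-hydroxy-2-[(1R,3S)-1,3-dimethyl-2,5-dioxocyclohexyl]acetate F4.
- L-Selectride, kept off the axial face by the axial side chain, delivers hydride equatorially, and the axial C5 alkoxide closes onto the ethyl ester to give 9.

**Step 7.** The secondary C7 may migrate competitively, because C3 carries the inductively withdrawing C2(OH)–C1(=O)O group. Addition of the peracid to the hindered carbonyl may also be slow.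

The fallback sets out from 9 and comes back at 12.
- Palladium(II)-catalysed aerobic dehydrogenation (Pd(TFA)2, DMSO, O2, AcOH, 80 °C), which can only involve C7–H and C6–H, gives the enone (1R,4R,5R)-4-hydroxy-5,7-dimethyl-2-oxabicyclo[3.3.1]non-7-ene-3,6-dione F5.
- The rival migrating carbon is now sp2 and conjugated, so Baeyer–Villiger oxidation should move C3 and give (1R,6R,9R)-9-hydroxy-1,4-dimethyl-2,7-dioxabicyclo[4.3.1]dec-4-ene-3,8-dione F6.
- The directed borane reduction and acid-catalysed acyl transfer of step 8 give the butenolide (5R)-3-methyl-5-[(2R,3S)-2,3,4-trihydroxy-2-methylbutyl]furan-2(5H)-one F7.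
- Hydrogenation (H2, Rh/Al2O3, EtOAc) from the butenolide face opposite the C5 side chain resets C7 cis to that chain and gives 12.

**Step 8.** Chemoselectivity between the two lactone carbonyls may be lost, or the reduction may stop at the bridged lactol.

The fallback sets out from 10 and comes back at 12 and separates the two events.
- CSA in MeOH at 40 °C lets the acyl groups change partners under thermodynamic control. Methanol opens the α-hydroxy δ-lactone, O5–H takes C8 and O3–H is released, which gives methyl (2R,3R)-2,3-dihydroxy-3-methyl-4-[(2S,4S)-4-methyl-5-oxooxolan-2-yl]butanoate F8.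
- F8 is an open-chain α-hydroxy methyl ester beside a second ester, the classical substrate class of the hydroxyl-directed BH3·SMe2/cat. NaBH4 reduction, which then gives 12.

## Further compounds

F1 | step 6 | (7R,9S)-7,9-dimethyl-1,4-dioxaspiro[4.5]decan-8-one (meso) | C[C@H]1CC2(C[C@@H](C)C1=O)OCCO2
F2 | step 6 | {[(9S)-7,9-dimethyl-1,4-dioxaspiro[4.5]dec-7-en-8-yl]oxy}trimethylsilane | C[C@H]1CC2(CC(C)=C1O[Si](C)(C)C)OCCO2
F3 | step 6 | ethyl (2R)-2-hydroxy-2-[(7R,9S)-7,9-dimethyl-8-oxo-1,4-dioxaspiro[4.5]decan-7-yl]acetate | C[C@H]1CC2(C[C@@](C)(C1=O)[C@@H](O)C(=O)OCC)OCCO2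
F4 | step 6 | ethyl (2R)-2-hydroxy-2-[(1R,3S)-1,3-dimethyl-2,5-dioxocyclohexyl]acetate | C[C@H]1CC(=O)C[C@@](C)(C1=O)[C@@H](O)C(=O)OCC
F5 | step 7 | (1R,4R,5R)-4-hydroxy-5,7-dimethyl-2-oxabicyclo[3.3.1]non-7-ene-3,6-dione | CC1=C[C@H]2C[C@@](C)(C1=O)[C@@H](O)C(=O)O2
F6 | step 7 | (1R,6R,9R)-9-hydroxy-1,4-dimethyl-2,7-dioxabicyclo[4.3.1]dec-4-ene-3,8-dione | CC1=C[C@H]2C[C@@](C)(OC1=O)[C@@H](O)C(=O)O2
F7 | step 7 | (5R)-3-methyl-5-[(2R,3S)-2,3,4-trihydroxy-2-methylbutyl]furan-2(5H)-one | OC[C@H](O)[C@](C)(O)C[C@@H]1C=C(C)C(=O)O1
F8 | step 8 | methyl (2R,3R)-2,3-dihydroxy-3-methyl-4-[(2S,4S)-4-methyl-5-oxooxolan-2-yl]butanoate | COC(=O)[C@H](O)[C@](C)(O)C[C@@H]1C[C@H](C)C(=O)O1
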